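Ring A (the benzo ring) of the target is locally symmetric about its C3a–C6 axis. C3a lies between the oxygen-bearing carbons C4 and C7a, and the formyl group sits on the axis. The dihydrofuran ring (O1, C2, C3, C3a, C7a) is therefore cut at C2–C3. This leads back to an achiral diaryldiazomethane whose ring A carries two identical 4-methoxybenzyl ethers. A chiral dirhodium carboxylate converts the diazo carbon into a carbene that inserts into an OCH2–H bond of either ether. One operation closes the ring, forms C2–C3 and sets both stereocentres, while the untouched ether protects the C4 oxygen. Acid later inverts C2 to the trans series.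

Key step: step 4

Assumption: Rh2(S-PTAD)4 is taken to deliver the (3S) series; if the sense of induction proves opposite, the equally available Rh2(R-PTAD)4 is used and nothing else changes.

Benzofuran numbering is used throughout. Ring B is the aryl group at C3 and ring C is the aryl group at C2. PTAD is (1-adamantyl)(phthalimido)acetate. The target is (2S,3S), trans.

Step 1
Reactants: 1 methyl 4-bromo-3,5-dihydroxybenzoate; 2 4-methoxybenzyl chloride
Product: 3 methyl 4-bromo-3,5-bis[(4-methoxyphenyl)methoxy]benzoate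
Conditions: K2CO3, n-Bu4NI (cat.), DMF, 60 °C
Reagents that add atoms: 4-methoxybenzyl chloride 2, COc1ccc(CCl)cc1
Why: Double Williamson ether synthesis, in which both acidic phenols of the symmetric diol are alkylated by the reactive benzylic chloride, so no differentiation of the two oxygens is needed.

Step 2
Reactants: 3 methyl 4-bromo-3,5-bis[(4-methoxyphenyl)methoxy]benzoate
Product: 4 {4-bromo-3,5-bis[(4-methoxyphenyl)methoxy]phenyl}methanol
Conditions: i-Bu2AlH, CH2Cl2, −78 → 0 °C; aq. potassium sodium tartrate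
Reagents that add atoms: none
Why: Hydride reduction of the ester to the primary alcohol leaves the aryl bromide and the aryl benzyl ethers untouched, and it gives the one oxidation level of the future formyl carbon that tolerates both an organolithium (as its alkoxide) and hydrazine.

Step 3
Reactants: 4 {4-bromo-3,5-bis[(4-methoxyphenyl)methoxy]phenyl}methanol; 5 3,5-dimethoxybenzonitrile
Product: 8 hydrazone {4-[(3,5-dimethoxyphenyl)(hydrazinylidene)methyl]-3,5-bis[(4-methoxyphenyl)methoxy]phenyl}methanol, via dilithiated arene 6 (not isolated), via N-H ketimine 7 (not isolated)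
Conditions: n-BuLi (2.1 equiv), THF, −78 °C; 5, −78 °C → rt; AcOH; N2H4·H2O, EtOH, 80 °C
Reagents that add atoms: 3,5-dimethoxybenzonitrile 5, COc1cc(cc(OC)c1)C#N; hydrazine (used as the hydrate), NN
Why: After alkoxide formation, bromine–lithium exchange at −78 °C outruns benzylic deprotonation, the 2,6-dialkoxyaryllithium adds once to the non-enolisable nitrile, and acetate-buffered transimination of the resulting N–H ketimine with hydrazine (loss of ammonia) should give the hydrazone without passing through the much less reactive di-ortho-substituted ketone.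

Step 4
Reactants: 8 hydrazone {4-[(3,5-dimethoxyphenyl)(hydrazinylidene)methyl]-3,5-bis[(4-methoxyphenyl)methoxy]phenyl}methanol
Product: 11 cis-dihydrobenzofuran (2R,3S)-3-(3,5-dimethoxyphenyl)-4-[(4-methoxyphenyl)methoxy]-2-(4-methoxyphenyl)-2,3-dihydro-1-benzofuran-6-carbaldehyde, via diazo alcohol 9 (not isolated), via diazo aldehyde 10 (not isolated)
Conditions: MnO2 (excess), CH2Cl2, rt; filtration; Rh2(S-PTAD)4 (1 mol %), CH2Cl2 (dilute), 0 °C → rt
Reagents that add atoms: none
Why: MnO2 dehydrogenates the hydrazone to diazo alcohol 9 at once and only then, more slowly, oxidises the benzylic alcohol to give 10, so that the formyl group appears after every N–H has gone; Rh2(S-PTAD)4 then expels N2 from 10 and holds C3 as a rhodium-bound carbene flanked by two aryl donors. The closest known reaction type is the enantioselective intramolecular C–H insertion of donor/donor (diaryl) rhodium carbenes into ortho benzyl ethers, which is established for 2,3-diaryl-2,3-dihydrobenzofurans. The ring O1–C2–C3–C3a–C7a closes by a 1,5-insertion through a five-membered, strongly asynchronous transition state in which a hydridic OCH2 hydrogen, activated by O1 and by the 4-methoxyphenyl ring, moves to C3 while C2–C3 forms. C3 is controlled by the chiral carboxylate pocket, which leaves one carbene face open, and C2 by the choice between the two enantiotopic hydrogens in the same transition state, whose compact geometry should place both aryl groups cis, (2R,3S). No selection between the two ethers is needed, because rotation about C3–C3a exchanges them and insertion into either gives 11, the other one remaining as the protecting group of the C4 oxygen. The step needs chemoselectivity over azine formation, carbonyl ylide formation at the formyl group and addition to the arenes, which the low electrophilicity of the donor/donor carbene, its shielding by two ortho substituents, the 1,5 proximity of the C–H bond and high dilution should secure.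

Step 5
Reactants: 11 cis-dihydrobenzofuran (2R,3S)-3-(3,5-dimethoxyphenyl)-4-[(4-methoxyphenyl)methoxy]-2-(4-methoxyphenyl)-2,3-dihydro-1-benzofuran-6-carbaldehyde
Product: 13 trans phenol (2S,3S)-3-(3,5-dimethoxyphenyl)-4-hydroxy-2-(4-methoxyphenyl)-2,3-dihydro-1-benzofuran-6-carbaldehyde, via cis phenol 12 (not isolated)
Conditions: CF3CO2H (10 vol %), C6HMe5 (5 equiv), CH2Cl2, 0 °C → rt
Reagents that add atoms: none
Why: Acidolysis of the 4-methoxybenzyl aryl ether (cation removed by Friedel–Crafts alkylation of the hindered pentamethylbenzene) frees the C4 hydroxyl, and because C2–O1 is an ether of the same 4-methoxybenzyl aryl type, the same acid ionises it reversibly, so that reclosure under thermodynamic control places the C2 aryl group anti to ring B at the untouched C3 stereocentre and turns (2R,3S) into (2S,3S).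

Step 6
Reactants: 13 trans phenol (2S,3S)-3-(3,5-dimethoxyphenyl)-4-hydroxy-2-(4-methoxyphenyl)-2,3-dihydro-1-benzofuran-6-carbaldehyde
Product: 14 (2S,3S)-3-(3,5-dihydroxyphenyl)-4-hydroxy-2-(4-hydroxyphenyl)-2,3-dihydro-1-benzofuran-6-carbaldehyde
Conditions: BBr3 (10 equiv), CH2Cl2, −78 °C → rt; H2O
Reagents that add atoms: none
Why: Lewis-acid cleavage of the three aryl methyl ethers (bromide attack at the methyl group of each boron-complexed ether) followed by hydrolysis should free all phenols and return the aldehyde, while C3 is not touched and any reversible opening at C2–O1 can only fall back to the favoured trans isomer.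

Compound list
1 | methyl 4-bromo-3,5-dihydroxybenzoate | COC(=O)c1cc(O)c(Br)c(O)c1 | starting material
2 | 4-methoxybenzyl chloride | COc1ccc(CCl)cc1 | starting material
3 | methyl 4-bromo-3,5-bis[(4-methoxyphenyl)methoxy]benzoate | COC(=O)c1cc(OCc2ccc(OC)cc2)c(Br)c(OCc2ccc(OC)cc2)c1 | intermediate
4 | {4-bromo-3,5-bis[(4-methoxyphenyl)methoxy]phenyl}methanol | OCc1cc(OCc2ccc(OC)cc2)c(Br)c(OCc2ccc(OC)cc2)c1 | intermediate
5 | 3,5-dimethoxybenzonitrile | COc1cc(cc(OC)c1)C#N | starting material
6 | dilithiated arene, lithium {4-lithio-3,5-bis[(4-methoxyphenyl)methoxy]phenyl}methoxide | [Li]OCc1cc(OCc2ccc(OC)cc2)c([Li])c(OCc2ccc(OC)cc2)c1 | intermediate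
7 | N-H ketimine, {4-[(3,5-dimethoxyphenyl)(imino)methyl]-3,5-bis[(4-methoxyphenyl)methoxy]phenyl}methanol | N=C(c1cc(OC)cc(OC)c1)c1c(OCc2ccc(OC)cc2)cc(CO)cc1OCc1ccc(OC)cc1 | intermediate
8 | hydrazone, {4-[(3,5-dimethoxyphenyl)(hydrazinylidene)methyl]-3,5-bis[(4-methoxyphenyl)methoxy]phenyl}methanol (C=N geometry irrelevant) | NN=C(c1cc(OC)cc(OC)c1)c1c(OCc2ccc(OC)cc2)cc(CO)cc1OCc1ccc(OC)cc1 | intermediate
9 | diazo alcohol, {4-[diazo(3,5-dimethoxyphenyl)methyl]-3,5-bis[(4-methoxyphenyl)methoxy]phenyl}methanol | [N-]=[N+]=C(c1cc(OC)cc(OC)c1)c1c(OCc2ccc(OC)cc2)cc(CO)cc1OCc1ccc(OC)cc1 | intermediate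
10 | diazo aldehyde, 4-[diazo(3,5-dimethoxyphenyl)methyl]-3,5-bis[(4-methoxyphenyl)methoxy]benzaldehyde | [N-]=[N+]=C(c1cc(OC)cc(OC)c1)c1c(OCc2ccc(OC)cc2)cc(C=O)cc1OCc1ccc(OC)cc1 | intermediate
11 | cis-dihydrobenzofuran, (2R,3S)-3-(3,5-dimethoxyphenyl)-4-[(4-methoxyphenyl)methoxy]-2-(4-methoxyphenyl)-2,3-dihydro-1-benzofuran-6-carbaldehyde | O=Cc1cc(OCc3ccc(OC)cc3)c2c(c1)O[C@@H](c1ccc(OC)cc1)[C@H]2c1cc(OC)cc(OC)c1 | intermediate
12 | cis phenol, (2R,3S)-3-(3,5-dimethoxyphenyl)-4-hydroxy-2-(4-methoxyphenyl)-2,3-dihydro-1-benzofuran-6-carbaldehyde | O=Cc1cc(O)c2c(c1)O[C@@H](c1ccc(OC)cc1)[C@H]2c1cc(OC)cc(OC)c1 | intermediate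
13 | trans phenol, (2S,3S)-3-(3,5-dimethoxyphenyl)-4-hydroxy-2-(4-methoxyphenyl)-2,3-dihydro-1-benzofuran-6-carbaldehyde | O=Cc1cc(O)c2c(c1)O[C@H](c1ccc(OC)cc1)[C@H]2c1cc(OC)cc(OC)c1 | intermediate
14 | (2S,3S)-3-(3,5-dihydroxyphenyl)-4-hydroxy-2-(4-hydroxyphenyl)-2,3-dihydro-1-benzofuran-6-carbaldehyde | O=Cc1cc(O)c2c(c1)O[C@H](c1ccc(O)cc1)[C@H]2c1cc(O)cc(O)c1 | target

Total step count: 6. Longest linear sequence: 6 steps (1 → 14).

Steps most likely to fail

Step 4 (key step).
- **What may go wrong:** The catalyst may discriminate the carbene faces poorly, because two ortho substituents twist ring A out of conjugation. The diazo compound may also decay to azine or ketone during the slower alcohol oxidation.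
- **Fallback (sets out from 8, returns at 13):** Stereocontrol is moved from the catalyst to a classical resolution. Oxidation of 8 as before and insertion with the achiral, bulky Rh2(O2CCPh3)4 should give the racemic cis-dihydrobenzofuran F1. The conditions of step 5 convert it into the racemic trans phenol F2. The C4 hydroxyl, which lies next to C3, is esterified with (S)-2-methoxy-2-phenylacetic acid (EDC·HCl, DMAP, CH2Cl2). This gives the (2S,3S) ester F3 and the (2R,3R) ester F4, which are separated by chromatography or crystallisation. K2CO3 in MeOH at 0 °C then releases 13 from F3.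

Step 3.
- **What may go wrong:** The addition–elimination at the imine carbon may stall, since two ortho benzyloxy groups shield it. Transimination would then stay incomplete, or hydrolysis to the inert ketone would take over.
- **Fallback (sets out from 7, returns at 8):** The N–N bond is made at the exposed nitrogen instead of by exchange at the crowded carbon. Ketimine 7 is isolated after an aqueous quench, which is feasible because hindered diaryl ketimines resist hydrolysis. It is N-aminated with O-(mesitylsulfonyl)hydroxylamine in CH2Cl2 at 0 °C to the hydrazonium mesitylenesulfonate F5. Aqueous NaHCO3 then liberates 8.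

Step 6.
- **What may go wrong:** Three methyl ethers need a long exposure to BBr3, during which the C2–O1 bond may ionise. Proton loss from C3 or oligomerisation could follow, and BBr3 may also attack the formyl group.
- **Fallback (sets out from 1, returns at 14):** The methyl ethers are replaced from the start by benzyl ethers, which leave under far milder conditions.
  - 3,5-Dihydroxybenzonitrile is benzylated (BnBr, K2CO3, DMF) to 3,5-bis(benzyloxy)benzonitrile F6.
  - Compound 1 is alkylated with commercial 4-(benzyloxy)benzyl chloride to the bis(benzyloxybenzyl) ester F7, which is reduced to the bromo alcohol F8.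
  - The operations of steps 3 to 5 then lead to the benzyl-series hydrazone F9, the benzyl-series cis-dihydrobenzofuran F10 and the benzyl-series trans phenol F11.
  - BCl3 with C6HMe5 in CH2Cl2 at −78 °C finally removes the three benzyl ethers within a short contact time to give 14.

Further compounds
F1 | step 4 | racemic cis-3-(3,5-dimethoxyphenyl)-4-[(4-methoxyphenyl)methoxy]-2-(4-methoxyphenyl)-2,3-dihydro-1-benzofuran-6-carbaldehyde (both enantiomers) | O=Cc1cc(OCc3ccc(OC)cc3)c2c(c1)O[C@@H](c1ccc(OC)cc1)[C@H]2c1cc(OC)cc(OC)c1.O=Cc1cc(OCc3ccc(OC)cc3)c2c(c1)O[C@H](c1ccc(OC)cc1)[C@@H]2c1cc(OC)cc(OC)c1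
F2 | step 4 | racemic trans-3-(3,5-dimethoxyphenyl)-4-hydroxy-2-(4-methoxyphenyl)-2,3-dihydro-1-benzofuran-6-carbaldehyde (both enantiomers) | O=Cc1cc(O)c2c(c1)O[C@H](c1ccc(OC)cc1)[C@H]2c1cc(OC)cc(OC)c1.O=Cc1cc(O)c2c(c1)O[C@@H](c1ccc(OC)cc1)[C@@H]2c1cc(OC)cc(OC)c1
F3 | step 4 | (2S,3S)-3-(3,5-dimethoxyphenyl)-6-formyl-2-(4-methoxyphenyl)-2,3-dihydro-1-benzofuran-4-yl (S)-2-methoxy-2-phenylacetate | O=Cc1cc(OC(=O)[C@@H](OC)c3ccccc3)c2c(c1)O[C@H](c1ccc(OC)cc1)[C@H]2c1cc(OC)cc(OC)c1
F4 | step 4 | (2R,3R)-3-(3,5-dimethoxyphenyl)-6-formyl-2-(4-methoxyphenyl)-2,3-dihydro-1-benzofuran-4-yl (S)-2-methoxy-2-phenylacetate | O=Cc1cc(OC(=O)[C@@H](OC)c3ccccc3)c2c(c1)O[C@@H](c1ccc(OC)cc1)[C@@H]2c1cc(OC)cc(OC)c1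
F5 | step 3 | hydrazonium 2,4,6-trimethylbenzenesulfonate of 8 | N[NH+]=C(c1cc(OC)cc(OC)c1)c1c(OCc2ccc(OC)cc2)cc(CO)cc1OCc1ccc(OC)cc1.Cc1cc(C)c(S(=O)(=O)[O-])c(C)c1
F6 | step 6 | 3,5-bis(benzyloxy)benzonitrile | N#Cc1cc(OCc2ccccc2)cc(OCc2ccccc2)c1
F7 | step 6 | methyl 4-bromo-3,5-bis{[4-(benzyloxy)phenyl]methoxy}benzoate | COC(=O)c1cc(OCc2ccc(OCc3ccccc3)cc2)c(Br)c(OCc2ccc(OCc3ccccc3)cc2)c1
F8 | step 6 | (4-bromo-3,5-bis{[4-(benzyloxy)phenyl]methoxy}phenyl)methanol | OCc1cc(OCc2ccc(OCc3ccccc3)cc2)c(Br)c(OCc2ccc(OCc3ccccc3)cc2)c1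
F9 | step 6 | (4-{[3,5-bis(benzyloxy)phenyl](hydrazinylidene)methyl}-3,5-bis{[4-(benzyloxy)phenyl]methoxy}phenyl)methanol | NN=C(c1cc(OCc2ccccc2)cc(OCc2ccccc2)c1)c1c(OCc2ccc(OCc3ccccc3)cc2)cc(CO)cc1OCc1ccc(OCc2ccccc2)cc1
F10 | step 6 | (2R,3S)-3-[3,5-bis(benzyloxy)phenyl]-2-[4-(benzyloxy)phenyl]-4-{[4-(benzyloxy)phenyl]methoxy}-2,3-dihydro-1-benzofuran-6-carbaldehyde | O=Cc1cc(OCc3ccc(OCc4ccccc4)cc3)c2c(c1)O[C@@H](c1ccc(OCc3ccccc3)cc1)[C@H]2c1cc(OCc2ccccc2)cc(OCc2ccccc2)c1
F11 | step 6 | (2S,3S)-3-[3,5-bis(benzyloxy)phenyl]-2-[4-(benzyloxy)phenyl]-4-hydroxy-2,3-dihydro-1-benzofuran-6-carbaldehyde | O=Cc1cc(O)c2c(c1)O[C@H](c1ccc(OCc3ccccc3)cc1)[C@H]2c1cc(OCc2ccccc2)cc(OCc2ccccc2)c1
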